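The numbers in the tables are calculated with constants of no real substance; the scatter is artificial.

Amounts first: here are the flasks, the readings and the questions.

all flasks: substrate 0.050 M
- amber: reagent 0.80 equiv; scavenger 0.80 equiv (fed, over 40 s); initiator 7 mol%; run made earlier
- teal: reagent 0.80 equiv; scavenger 0.80 equiv (fed, over 40 s); initiator 11 mol%; run made earlier
- flask: reagent 0.800 equiv; scavenger 0.800 equiv (fed, over 40 s); initiator 5 mol%; time 30 min

- amber (time / min: substrate / %, target / %): 3.00: 52.8, 35.5; 6.00: 41.6, 46.8; 15.0: 33.1, 52.3; 40.0: 33.2, 54.3
- teal (time / min: substrate / %, target / %): 3.00: 42.5, 41.3; 6.00: 27.8, 51.4; 15.0: 20.9, 58.0; 40.0: 19.6, 60.0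

(each reading ± 0.5 percentage points)

1. part of the substrate that has reacted at 30 min
2. share of the unused reagent that is free and not bound as idle adduct, at 30 min

- the earlier runs do not show how much of reagent is bound; that part of a forecast is a guess

Amber's substrate reads 33.1% at 15.0 min and 33.2% at 40.0 min, so that run stops short. I assume the flask has stopped by 30 min too. I make three assumptions: one reagent goes per target, reagent falls pseudo-first-order at a rate going as √[initiator], and [initiator] decays exponentially at constant k. That rate then integrates in closed form:

D = ln(reagent charged / reagent left at the stop) = (2a/k)·√(initiator charged)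

From the last target readings, amber gives 1.14 and teal 1.39. Their ratio is 1.22, and the root of their loadings is 1.25. Scaled to the flask's loading, the two runs average 0.947. This is my estimate of the flask's dead-end depth D, the log of reagent charged over reagent left at the stop.

reagent left = 38.8% of its charge
target = 49.0% of the substrate

In amber and teal, some substrate has also gone without becoming target. Amber's last pair gives that gap as 1.79 times the loading, so I reckon reacted substrate in the flask at 57.9%. This gap is my weak link, since it rests on one pair with scatter 0.5 percentage points in each reading. The pairs at 15.0 min and 40.0 min in both runs give 1.91, so I commit to 58.5%.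

The forecast says 55.5% and 40%; of the second it says “the free share is only a wide guess”. I have no number of my own for that share.

The flask gives 58.2% and 99.6%.

    initiator → 2 initiating radical (k = 0.00767 s⁻¹)
    substrate + initiating radical → capped initiator + first chain carrier (k = 9.19 × 10⁵ L mol⁻¹ s⁻¹)
    reagent + first chain carrier → target + second chain carrier (k = 15500 L mol⁻¹ s⁻¹)
    substrate + second chain carrier → released group + first chain carrier (k = 13900 L mol⁻¹ s⁻¹)
    first chain carrier → ended carrier (k = 8.50 s⁻¹)
    2 first chain carrier → ended chains A (k = 2.00 × 10⁸ L mol⁻¹ s⁻¹)
    2 second chain carrier → ended chains B (k = 2.40 × 10⁶ L mol⁻¹ s⁻¹)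
    reagent + released group ⇌ idle adduct, settled at all times (K = 62.2 L mol⁻¹)
    scavenger + released group → scavenged by-product (k = 0.358 L mol⁻¹ s⁻¹)

At 30.0 min the flask holds 39.6% of its reagent, a depth of 0.926 against my 0.947. Idle adduct in the flask stands at 6.46 × 10⁻⁵ M, and the forecast's guess lies 60 points below the free share. The neighbour flask has 0.480 equiv of reagent, with its other charges as in the flask. D holds no reagent charge, so I keep 0.947:

reagent left 38.8%, target 29.4%, substrate reacted 38.9%

That neighbour flask gives reagent left 37.7%, target 29.9% and substrate reacted 39.9%.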